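The reagent was what I had to settle: was going from 1.30 equiv to 2.20 equiv worth the charge for a reading at 12 min?

| flask | starting material | reagent | protic impurity | free catalyst | remark | time |
|---|---|---|---|---|---|---|
| alpha | 0.10 M | 1 equiv | 0.010 M | 0.1 mol% | run made earlier |  |
| epsilon | 0.10 M | 1.5 equiv | 0.010 M | 0.1 mol% | run made earlier |  |
| north-east | 0.10 M | 2.20 equiv | 0.0100 M | 0.1 mol% |  | 12 min |
| south | 0.10 M | 1.30 equiv | 0.0100 M | 0.1 mol% |  | 12 min |
| north | 0.10 M | 1.70 equiv | 0.0100 M | 0.1 mol% |  | 12 min |

| run | time / min | starting material / % | product / % |
|---|---|---|---|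
| alpha | 0.500 | 93.5 | 1.7 |
| alpha | 0.833 | 90.2 | 1.7 |
| alpha | 1.33 | 89.7 | 2.5 |
| alpha | 2.00 | 86.5 | 2.4 |
| alpha | 4.00 | 83.5 | 5.5 |
| alpha | 6.00 | 82.6 | 7.6 |
| epsilon | 0.417 | 94.3 | 2.1 |
| epsilon | 1.33 | 86.5 | 2.0 |
| epsilon | 2.00 | 85.9 | 3.9 |
| epsilon | 3.00 | 84.2 | 4.9 |
| epsilon | 5.00 | 81.0 | 9.4 |
| epsilon | 6.00 | 79.8 | 11.6 |

(scatter of a reading: 1 percentage point)

1. part of the starting material that has reacted at the end, north-east
2. part of the starting material that has reacted at the end, south
3. part of the starting material that has reacted at the end, north
4. what raising the equivalents of reagent from its lowest to its highest value here does to the part of the starting material that has reacted (changes below 5 percentage points count as none) (no change / it rises / it falls)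



By 2.00 min in the alpha run, 11.1% of the starting material had gone without appearing as product. The protic impurity was charged at 10.0% of the starting material, so I wrote that share off and kept f = 90.0% as the part open to the catalysed reaction. Product at 6.00 min then went up 1.53-fold from alpha to epsilon, while the reagent went up 1.50-fold, so I let the reagent concentration set the order. I treated the starting material as pseudo-first-order, with the reagent held at its charge.

That gave me one quantity, κ, the rate constant per equivalent of reagent: product divided by f, by the equivalents E and by the time t. Alpha gave 0.0141 min⁻¹ per equivalent and epsilon 0.0143 min⁻¹, and I carried their mean, κ = 0.0142 min⁻¹.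

With f·exp(−κEt) left, my reckoning had 27.9% reacted in south, 32.6% in north and 38.1% in north-east. The rise of 10 percentage points was more than the 5 points that counts as a change, so I decided for the higher charge.

The forecast, calling the rate “roughly first order in reagent”, gave 27%, 32.5% and 38% in the same order, with the verdict it rises. These were close to my figures but not the same ones.

The flasks gave 27.2%, 31.2% and 35.5% in the same order, and the answer on the trend was it rises, by 8.3 points.

    reagent + free catalyst → catalyst intermediate A (k = 2.70 M⁻¹ s⁻¹)
    starting material + catalyst intermediate A → catalyst intermediate B (k = 32.0 M⁻¹ s⁻¹)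
    catalyst intermediate B ⇌ by-product + catalyst intermediate C (K = 0.180 M, k = 2.00 s⁻¹)
    catalyst intermediate C → free catalyst + product (k = 180 s⁻¹)
    reagent + by-product ⇌ idle adduct, settled at all times (K = 130 M⁻¹)
    starting material + protic impurity → quenched substrate (k = 0.370 M⁻¹ s⁻¹)

Read back from the north-east result, κ was 0.0126 min⁻¹ per equivalent, less than the carried value. For the neighbouring flask, the same as north but with 2.90 equiv of reagent, κ gave 45.1% reacted at 12 min, and the flask gave 40.5%. There, free catalyst stood at 61.0% of the catalyst charged, against 75.0% in north.

The readings were generated by integration for an exercise; scatter was added.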